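Assumption 1: (S)-MeO-F12-BIPHEP is taken to give the (2S)-flavanone in step 8, as (S)-biaryl bisphosphines do with cyclic enones; if a model chromone shows the opposite sense, the (R)-ligand is used with no other change.
Assumption 2: "unit E" is the C-3-linked eriodictyol-type chromanone (locants 2–8) and "unit N" the C-8-linked naringenin-type chromanone (locants 2''–8''). Compounds 9–13 are racemic trans and are drawn as the (2R,3S) enantiomer that leads to the target.

**Retrosynthetic overview**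
1. Global hydrogenolysis of benzyl ethers last; C-2'' comes from a ligand-controlled Rh-catalysed 1,4-arylation of an 8-substituted chromone, and the two diastereomers formed from racemic unit E are then separated.
2. The chromone ring of unit N comes from an o-hydroxyacetophenone built on the pendant phloroglucinol ring (acetylation, chelation-controlled debenzylation, enaminone cyclisation).
3. Unit E (trans-2,3-diarylchromanone) comes from a 2-hydroxydeoxybenzoin and 3,4-bis(benzyloxy)benzaldehyde by Knoevenagel/oxa-Michael under thermodynamic control.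
4. The deoxybenzoin, which already holds the C-3/C-8'' bond, comes from Pd-catalysed ketone α-arylation of two phloroglucinol-derived pieces.
5. Ring order: pyranone of unit E, then pyranone of unit N, then its 2''-aryl group.

**Route**

Step 1
Reactants: 1 2',4',6'-trihydroxyacetophenone
Product: 2 2',4',6'-tris(benzyloxy)acetophenone
Conditions: BnBr (3.6 equiv), K2CO3 (4 equiv), DMF, 70 °C
Reagents that add atoms: benzyl bromide, BrCc1ccccc1
Why: Williamson etherification (SN2 O-benzylation) of all three phenoxides, with excess reagent in DMF forcing the chelated ortho hydroxyls to react.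

Step 2
Reactants: 3 1,3,5-tris(benzyloxy)benzene
Product: 4 2-bromo-1,3,5-tris(benzyloxy)benzene
Conditions: NBS (1.0 equiv), CH2Cl2, −20 to 0 °C
Reagents that add atoms: N-bromosuccinimide, O=C1CCC(=O)N1Br
Why: Electrophilic aromatic bromination of a symmetric, highly activated arene gives a single monobromide when one equivalent is used cold.

Step 3
Reactants: 2 2',4',6'-tris(benzyloxy)acetophenone; 4 2-bromo-1,3,5-tris(benzyloxy)benzene
Product: 5 1,2-bis[2,4,6-tris(benzyloxy)phenyl]ethan-1-one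
Conditions: Pd2(dba)3 (2.5 mol %), XPhos (10 mol %), NaOtBu (2.4 equiv), toluene, 90 °C
Reagents that add atoms: none
Why: Buchwald–Hartwig-type ketone α-arylation (oxidative addition of 4 to zerovalent palladium, enolate binding, reductive elimination) stops at monoarylation because the product rests as a hindered enolate.

Step 4
Reactants: 5 1,2-bis[2,4,6-tris(benzyloxy)phenyl]ethan-1-one
Product: 6 1-[2,4-bis(benzyloxy)-6-hydroxyphenyl]-2-[2,4,6-tris(benzyloxy)phenyl]ethan-1-one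
Conditions: MgBr2·OEt2 (3 equiv), toluene/Et2O, 80 °C; then 1 M HCl
Reagents that add atoms: none
Why: Chelation-controlled Lewis-acid debenzylation cleaves only a benzyl ether ortho to the ketone (six-membered magnesium chelate), and the two such ethers are equivalent, so one phenol results.

Step 5
Reactants: 6 1-[2,4-bis(benzyloxy)-6-hydroxyphenyl]-2-[2,4,6-tris(benzyloxy)phenyl]ethan-1-one; 7 3,4-bis(benzyloxy)benzaldehyde
Product: 9 (±)-trans-(2R*,3S*)-5,7-bis(benzyloxy)-2-[3,4-bis(benzyloxy)phenyl]-3-[2,4,6-tris(benzyloxy)phenyl]chroman-4-one, via alpha-aryl chalcone 8 (not isolated)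
Conditions: piperidine (0.5 equiv), DBU (0.5 equiv), toluene/2-butanol, reflux, Dean–Stark
Reagents that add atoms: none
Why: Knoevenagel condensation followed by intramolecular oxa-Michael addition closes the pyranone, and base equilibration at C-2 (retro-oxa-Michael) and C-3 (enolisation) gives the diequatorial 2,3-trans racemate.

Step 6
Reactants: 9 (±)-trans-5,7-bis(benzyloxy)-2-[3,4-bis(benzyloxy)phenyl]-3-[2,4,6-tris(benzyloxy)phenyl]chroman-4-one
Product: 11 (±)-trans-3-[3-acetyl-4,6-bis(benzyloxy)-2-hydroxyphenyl]-7-(benzyloxy)-2-[3,4-bis(benzyloxy)phenyl]-5-hydroxychroman-4-one, via acetyl ketone 10 (not isolated)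
Conditions: AcOH (1.3 equiv), (CF3CO)2O (2 equiv), H3PO4 (cat.), CH2Cl2, 0 °C to rt; evaporate; BCl3 (2.5 equiv), CH2Cl2, −78 °C; then H2O
Reagents that add atoms: acetic acid, CC(=O)O
Why: Friedel–Crafts acetylation through the mixed anhydride hits the most electron-rich (pendant trialkoxy) ring, and chelation-controlled BCl3 debenzylation then removes the unit E 5-O-benzyl and, on the pendant ring, the doubly flanked benzyl ether between the acetyl group and the chromanone substituent in preference to the less crowded ortho ether.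

Step 7
Reactants: 11 (±)-trans-3-[3-acetyl-4,6-bis(benzyloxy)-2-hydroxyphenyl]-7-(benzyloxy)-2-[3,4-bis(benzyloxy)phenyl]-5-hydroxychroman-4-one
Product: 13 (±)-trans-7-(benzyloxy)-2-[3,4-bis(benzyloxy)phenyl]-3-[5,7-bis(benzyloxy)-4-oxo-4H-chromen-8-yl]-5-hydroxychroman-4-one, via enaminone 12 (not isolated)
Conditions: Me2NCH(OMe)2 (2 equiv), toluene, 90 °C; then conc. HCl, CH2Cl2, rt
Reagents that add atoms: N,N-dimethylformamide dimethyl acetal, COC(OC)N(C)C
Why: Enaminone formation at the methyl ketone and acid-promoted addition–elimination (enaminone chromone synthesis) close the pyranone through the only free ortho hydroxyl, which places unit E at C-8''.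

Step 8
Reactants: 13 (±)-trans-7-(benzyloxy)-2-[3,4-bis(benzyloxy)phenyl]-3-[5,7-bis(benzyloxy)-4-oxo-4H-chromen-8-yl]-5-hydroxychroman-4-one; 14 4-(benzyloxy)phenylboronic acid
Product: 15 (2R,3S)-7-(benzyloxy)-2-[3,4-bis(benzyloxy)phenyl]-3-{(2S)-5,7-bis(benzyloxy)-2-[4-(benzyloxy)phenyl]-4-oxochroman-8-yl}-5-hydroxychroman-4-one
Conditions: [Rh(OH)(cod)]2 (3 mol %), (S)-MeO-F12-BIPHEP (6.6 mol %), 14 (4 equiv), toluene/H2O 20:1, 40 °C; SiO2 chromatography then preparative HPLC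
Reagents that add atoms: none
Why: Hayashi–Miyaura asymmetric 1,4-addition (aryl transfer from monovalent rhodium under ligand control) sets C-2'' as S in both enantiomers of 13, and separating the two resulting diastereomers selects the (2R,3S) unit E (at most 50 % of the material).

Step 9
Reactants: 15 (2R,3S)-7-(benzyloxy)-2-[3,4-bis(benzyloxy)phenyl]-3-{(2S)-5,7-bis(benzyloxy)-2-[4-(benzyloxy)phenyl]-4-oxochroman-8-yl}-5-hydroxychroman-4-one
Product: 16 (2R,3S)-2-(3,4-dihydroxyphenyl)-3-[(2S)-5,7-dihydroxy-2-(4-hydroxyphenyl)-4-oxochroman-8-yl]-5,7-dihydroxychroman-4-one (CNP0105436.2)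
Conditions: H2 (1 atm), Pd/C (10 %), EtOAc/MeOH, rt, monitored and stopped at full debenzylation
Reagents that add atoms: none
Why: Catalytic hydrogenolysis removes all six O-benzyl groups under neutral conditions, so neither the retro-oxa-Michael-labile C-2/C-2'' nor the enolisable C-3 is disturbed.

**Compound list**
1 | 2',4',6'-trihydroxyacetophenone | CC(=O)c1c(O)cc(O)cc1O | starting material
2 | 2',4',6'-tris(benzyloxy)acetophenone | CC(=O)c1c(OCc2ccccc2)cc(OCc2ccccc2)cc1OCc1ccccc1 | intermediate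
3 | 1,3,5-tris(benzyloxy)benzene | c1ccc(COc2cc(OCc3ccccc3)cc(OCc3ccccc3)c2)cc1 | starting material
4 | 2-bromo-1,3,5-tris(benzyloxy)benzene | Brc1c(OCc2ccccc2)cc(OCc2ccccc2)cc1OCc1ccccc1 | intermediate
5 | 1,2-bis[2,4,6-tris(benzyloxy)phenyl]ethan-1-one | O=C(Cc1c(OCc2ccccc2)cc(OCc2ccccc2)cc1OCc1ccccc1)c1c(OCc2ccccc2)cc(OCc2ccccc2)cc1OCc1ccccc1 | intermediate
6 | 1-[2,4-bis(benzyloxy)-6-hydroxyphenyl]-2-[2,4,6-tris(benzyloxy)phenyl]ethan-1-one | O=C(Cc1c(OCc2ccccc2)cc(OCc2ccccc2)cc1OCc1ccccc1)c1c(O)cc(OCc2ccccc2)cc1OCc1ccccc1 | intermediate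
7 | 3,4-bis(benzyloxy)benzaldehyde | O=Cc1ccc(OCc2ccccc2)c(OCc2ccccc2)c1 | starting material
8 | (E)-1-[2,4-bis(benzyloxy)-6-hydroxyphenyl]-3-[3,4-bis(benzyloxy)phenyl]-2-[2,4,6-tris(benzyloxy)phenyl]prop-2-en-1-one (not isolated) | O=C(c1c(O)cc(OCc2ccccc2)cc1OCc1ccccc1)/C(c1c(OCc2ccccc2)cc(OCc2ccccc2)cc1OCc1ccccc1)=C/c1ccc(OCc2ccccc2)c(OCc2ccccc2)c1 | intermediate
9 | (±)-trans-(2R*,3S*)-5,7-bis(benzyloxy)-2-[3,4-bis(benzyloxy)phenyl]-3-[2,4,6-tris(benzyloxy)phenyl]chroman-4-one | c1ccccc1COc1cc(OCc2ccccc2)cc(OCc2ccccc2)c1[C@@H]1C(=O)c2c(OCc3ccccc3)cc(OCc3ccccc3)cc2O[C@H]1c1ccc(OCc2ccccc2)c(OCc2ccccc2)c1 | intermediate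
10 | (±)-trans-3-[3-acetyl-2,4,6-tris(benzyloxy)phenyl]-5,7-bis(benzyloxy)-2-[3,4-bis(benzyloxy)phenyl]chroman-4-one (not isolated) | CC(=O)c1c(OCc2ccccc2)cc(OCc2ccccc2)c([C@@H]2C(=O)c3c(OCc4ccccc4)cc(OCc4ccccc4)cc3O[C@H]2c2ccc(OCc3ccccc3)c(OCc3ccccc3)c2)c1OCc1ccccc1 | intermediate
11 | (±)-trans-3-[3-acetyl-4,6-bis(benzyloxy)-2-hydroxyphenyl]-7-(benzyloxy)-2-[3,4-bis(benzyloxy)phenyl]-5-hydroxychroman-4-one | CC(=O)c1c(OCc2ccccc2)cc(OCc2ccccc2)c([C@@H]2C(=O)c3c(O)cc(OCc4ccccc4)cc3O[C@H]2c2ccc(OCc3ccccc3)c(OCc3ccccc3)c2)c1O | intermediate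
12 | (±)-trans-7-(benzyloxy)-2-[3,4-bis(benzyloxy)phenyl]-3-{4,6-bis(benzyloxy)-3-[(E)-3-(dimethylamino)prop-2-enoyl]-2-hydroxyphenyl}-5-hydroxychroman-4-one (not isolated) | CN(C)/C=C/C(=O)c1c(OCc2ccccc2)cc(OCc2ccccc2)c([C@@H]2C(=O)c3c(O)cc(OCc4ccccc4)cc3O[C@H]2c2ccc(OCc3ccccc3)c(OCc3ccccc3)c2)c1O | intermediate
13 | (±)-trans-7-(benzyloxy)-2-[3,4-bis(benzyloxy)phenyl]-3-[5,7-bis(benzyloxy)-4-oxo-4H-chromen-8-yl]-5-hydroxychroman-4-one | O=c1ccoc2c1c(OCc1ccccc1)cc(OCc1ccccc1)c2[C@@H]1C(=O)c2c(O)cc(OCc3ccccc3)cc2O[C@H]1c1ccc(OCc2ccccc2)c(OCc2ccccc2)c1 | intermediate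
14 | 4-(benzyloxy)phenylboronic acid | OB(O)c1ccc(OCc2ccccc2)cc1 | starting material
15 | (2R,3S)-7-(benzyloxy)-2-[3,4-bis(benzyloxy)phenyl]-3-{(2S)-5,7-bis(benzyloxy)-2-[4-(benzyloxy)phenyl]-4-oxochroman-8-yl}-5-hydroxychroman-4-one | O=C1C[C@@H](c2ccc(OCc3ccccc3)cc2)Oc2c1c(OCc1ccccc1)cc(OCc1ccccc1)c2[C@@H]1C(=O)c2c(O)cc(OCc3ccccc3)cc2O[C@H]1c1ccc(OCc2ccccc2)c(OCc2ccccc2)c1 | intermediate
16 | (2R,3S)-2-(3,4-dihydroxyphenyl)-3-[(2S)-5,7-dihydroxy-2-(4-hydroxyphenyl)-4-oxochroman-8-yl]-5,7-dihydroxychroman-4-one | O=C1C[C@@H](c2ccc(O)cc2)Oc2c1c(O)cc(O)c2[C@@H]1C(=O)c2c(O)cc(O)cc2O[C@H]1c1ccc(O)c(O)c1 | target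

**Totals and risks**
Total step count: 9. Longest linear sequence: 8 steps (1, 3, 4, 5, 6, 7, 8, 9 from compound 1); step 2 is the side branch.

Three steps most likely to fail:

Step 3 (α-arylation with two di-ortho-substituted, electron-rich partners). The fallback sets out from 2 and comes back at 5. Oxidative 1,2-aryl migration of 2 with PhI(OAc)2 and catalytic H2SO4 in HC(OMe)3/MeOH gives methyl [2,4,6-tris(benzyloxy)phenyl]acetate F1. Hydrolysis with LiOH in THF/H2O gives [2,4,6-tris(benzyloxy)phenyl]acetic acid F2. Friedel–Crafts acylation of 3 with F2, activated by (CF3CO)2O and catalytic H3PO4 in CH2Cl2, then gives 5 without any cross-coupling.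

Step 6 (which of the two acetyl-flanking benzyl ethers BCl3 removes). The fallback sets out from 9 and comes back at 11, replacing selective deprotection by selective protection. Compound 9 is acetylated as before and 10 is isolated. Exhaustive hydrogenolysis of 10 (H2, Pd/C, THF/MeOH) gives (±)-trans-3-(3-acetyl-2,4,6-trihydroxyphenyl)-2-(3,4-dihydroxyphenyl)-5,7-dihydroxychroman-4-one F3. Benzylation with BnBr (5 equiv) and K2CO3 in acetone at rt caps the five unchelated hydroxyls. The unit E 5-OH and the crowded pendant hydroxyl between the acetyl group and the chromanone stay free because they are carbonyl-chelated and hindered, which is 11.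

Step 8 (1,4-arylation of an electron-rich, hindered 5,7-dialkoxychromone, then diastereomer separation). The fallback sets out from 11 and comes back at 15, building the pyranone of unit N through a chalcone. Claisen–Schmidt condensation of 11 with commercial 4-(benzyloxy)benzaldehyde (KOH, EtOH/THF, rt) gives (±)-trans-7-(benzyloxy)-2-[3,4-bis(benzyloxy)phenyl]-3-{4,6-bis(benzyloxy)-3-[(E)-3-(4-benzyloxyphenyl)prop-2-enoyl]-2-hydroxyphenyl}-5-hydroxychroman-4-one F4. Intramolecular oxa-Michael cyclisation with a quinidine- or quinine-derived bifunctional thiourea (pseudoenantiomer chosen for the configuration of 15; toluene, 0 °C) closes the ring with the 2''S preference. Compound 15 is then separated by chromatography from (2S,3R)-7-(benzyloxy)-2-[3,4-bis(benzyloxy)phenyl]-3-{(2S)-5,7-bis(benzyloxy)-2-[4-(benzyloxy)phenyl]-4-oxochroman-8-yl}-5-hydroxychroman-4-one F5, with a final chiral-stationary-phase HPLC pass if control at C-2'' is incomplete.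

**Further compounds**
F1 | step 3 | methyl [2,4,6-tris(benzyloxy)phenyl]acetate | COC(=O)Cc1c(OCc2ccccc2)cc(OCc2ccccc2)cc1OCc1ccccc1
F2 | step 3 | [2,4,6-tris(benzyloxy)phenyl]acetic acid | OC(=O)Cc1c(OCc2ccccc2)cc(OCc2ccccc2)cc1OCc1ccccc1
F3 | step 6 | (±)-trans-3-(3-acetyl-2,4,6-trihydroxyphenyl)-2-(3,4-dihydroxyphenyl)-5,7-dihydroxychroman-4-one | CC(=O)c1c(O)cc(O)c([C@@H]2C(=O)c3c(O)cc(O)cc3O[C@H]2c2ccc(O)c(O)c2)c1O
F4 | step 8 | (±)-trans-7-(benzyloxy)-2-[3,4-bis(benzyloxy)phenyl]-3-{4,6-bis(benzyloxy)-3-[(E)-3-(4-benzyloxyphenyl)prop-2-enoyl]-2-hydroxyphenyl}-5-hydroxychroman-4-one | O=C(/C=C/c1ccc(OCc2ccccc2)cc1)c1c(OCc2ccccc2)cc(OCc2ccccc2)c([C@@H]2C(=O)c3c(O)cc(OCc4ccccc4)cc3O[C@H]2c2ccc(OCc3ccccc3)c(OCc3ccccc3)c2)c1O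
F5 | step 8 | (2S,3R)-7-(benzyloxy)-2-[3,4-bis(benzyloxy)phenyl]-3-{(2S)-5,7-bis(benzyloxy)-2-[4-(benzyloxy)phenyl]-4-oxochroman-8-yl}-5-hydroxychroman-4-one | O=C1C[C@@H](c2ccc(OCc3ccccc3)cc2)Oc2c1c(OCc1ccccc1)cc(OCc1ccccc1)c2[C@H]1C(=O)c2c(O)cc(OCc3ccccc3)cc2O[C@@H]1c1ccc(OCc2ccccc2)c(OCc2ccccc2)c1
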